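**Retrosynthetic overview**
1. Ring numbering: C1 (isopropenyl), C2=C3 (methyl on C3), C4 (C7H2–O–coumarin), C5 (methyl; chain C8H2–C9H2–C10O2H), C6H2. The plan rests on one feature of the carbocycle C1–C6. C7 and C8 sit cis on the neighbouring C4 and C5, and C3 and C6 are 1,4-related, which is the footprint of an exo furan/cyclic anhydride adduct whose oxygen spans C3 and C6.
2. Late bonds: the C10 acid from its methyl ester, C7–O(aryl) by Mitsunobu etherification, and C8=C9 by Horner–Wadsworth–Emmons olefination followed by 1,4-reduction.
3. C6H2 comes from a C6 carbinol (Barton–McCombie). That carbinol, the C1–isopropenyl bond and C2=C3 all arise in one rhodium-catalysed syn opening of a 7-oxabicyclo[2.2.1]heptene by an isopropenylboronate, in which the bridge passes its face on to C1.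
4. The bicycle comes from 2-methylfuran and citraconic anhydride by a Diels–Alder reaction (bonds C3–C4 and C5–C6). The carbocycle is the only ring built (step 1, with a temporary oxygen bridge that is cut in step 5); the coumarin is bought.
5. The adduct is racemic. The antipodes are parted at the primary diol by a lipase, which also tells C7 from C8. The later C6 carbinol, wedged between quaternary C5 and branched C1, is too crowded for an enzyme.

Key step: step 1

Assumption: the lipase of step 3 is taken to acetylate the enantiomer that is drawn, which is to be proved by X-ray analysis of a crystalline ester. If the sense is the reverse, the recovered diol is the needed antipode and is acetylated chemically at O7 to the same monoacetate. The ligand antipode of step 5 is picked by two small test runs.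

**Step 1**
Reactants: 1 2-methylfuran; 2 citraconic anhydride
Product: 3 exo-2,4-dimethyl-7-oxabicyclo[2.2.1]hept-5-ene-2,3-dicarboxylic anhydride (racemate; the needed (1R,2S,3R,4S) enantiomer is drawn; carbonyl carbons C7 and C8 exo and cis; C5 methyl endo; bridgehead methyl on C3 next to the anhydride CH)
Conditions: neat, 1 (3 equiv), 1.0 GPa, 25 °C, 72 h; excess 1 stripped below 20 °C, crude solid used at once
Reagents that add atoms: none
Why: The furan diene (C3, C2, C1, C6) adds suprafacially in a thermal [4π+2π] cycloaddition to the C4=C5 bond of the anhydride; the closest known reaction type is the reversible Diels–Alder reaction of furans with maleic-type anhydrides, driven here by pressure because a trisubstituted dienophile gives a poorly placed equilibrium at ambient pressure. The six-membered carbocycle C1–C6 closes in one concerted, asynchronous event through the new bonds C3–C4 and C5–C6, and the furan oxygen remains as the one-atom bridge C3–O–C6 of the 7-oxabicyclo[2.2.1]heptene. C4 and C5 are set cis because the anhydride ring locks the Z geometry; C3 and C6 are tied to each other by the bridge and to C4/C5 by the exo mode (C7 and C8 syn to oxygen, C5 methyl endo), which is the energy minimum reached by equilibration and is also favoured by the endo preference of a dienophile methyl group. The step needs the orientation that joins the methyl-bearing furan carbon to the anhydride CH: this pairs each fully substituted carbon with a CH partner, avoids two adjacent quaternary carbons, and agrees with the frontier orbitals (largest HOMO coefficient at the free furan α-carbon, larger LUMO coefficient at the methyl-bearing alkene carbon). Cycloreversion has a very small activation volume, so less stable isomers should still revert under pressure and the sorting should go on. The adduct is racemic and thermally labile, so it is kept cold and reduced directly; the absolute configuration is selected in step 3.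

**Step 2**
Reactants: 3 exo anhydride adduct
Product: 4 [(1R,2R,3S,4S)-2,4-dimethyl-7-oxabicyclo[2.2.1]hept-5-ene-2,3-diyl]dimethanol (racemate; needed enantiomer drawn; both CH2OH groups exo)
Conditions: LiAlH4 (3 equiv), THF, −30 → 25 °C; then H2O/aq NaOH
Reagents that add atoms: none
Why: Exhaustive LiAlH4 reduction of a cyclic anhydride to the 1,4-diol is standard for furan–anhydride adducts; it is started cold so that hydride attack outpaces cycloreversion, it leaves the alkene, the ether bridge and all four stereocentres alone, and once both carbonyl groups are gone the bicycle can no longer revert.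

**Step 3**
Reactants: 4 racemic diol
Product: 5 C7 monoacetate of the (1R,2R,3S,4S) diol = [(1S,2S,3R,4R)-3-(hydroxymethyl)-1,3-dimethyl-7-oxabicyclo[2.2.1]hept-5-en-2-yl]methyl acetate (single enantiomer)
Conditions: lipase PS from Burkholderia cepacia (immobilised), vinyl acetate (3 equiv), MTBE, 30 °C, stopped near half conversion; chromatography
Reagents that add atoms: vinyl acetate, C=COC(C)=O
Why: Lipase-catalysed irreversible transesterification (kinetic resolution) is established for telling apart the two hydroxymethyl arms of exo-7-oxanorbornane-2,3-dimethanols, so only the enantiomer of 4 that offers its less hindered C7 hydroxyl in the favoured arm position should be acetylated while the antipode offers the neopentyl C8 hydroxyl there and stays behind, which gives resolution, C7/C8 differentiation and C7 protection in one operation without creating a stereocentre.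

**Step 4**
Reactants: 5 monoacetate
Product: 6 C7 acetate C8 tert-butyldimethylsilyl ether of the bicyclic diol (configuration unchanged)
Conditions: TBSCl, imidazole, DMF, 25 °C
Reagents that add atoms: tert-butyldimethylsilyl chloride, CC(C)(C)[Si](C)(C)Cl
Why: Routine silyl ether protection of the remaining neopentyl primary alcohol, needed so that the C6 hydroxyl set free in step 5 is the only one in the molecule; imidazole is too weak a base to move the acetate from O7 to O8.

**Step 5**
Reactants: 6 protected oxabicycle; 7 isopropenylboronic acid pinacol ester
Product: 8 cyclohex-2-enol with isopropenyl at C1, OH at C6, CH2OTBS at C5 and CH2OAc at C4 all on one face, C5 methyl on the other face, methyl on C3 of C2=C3; (1S,4S,5R,6R) in the ring numbering used here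
Conditions: [Rh(cod)Cl]2 (2.5 mol %), Josiphos ligand PPF-P(t-Bu)2 (5 mol %, antipode matched to 6), 7 (1.5 equiv), Cs2CO3 (0.5 equiv, aq), THF, 25 → 40 °C
Reagents that add atoms: none
Why: Rhodium-catalysed ring opening of an oxabicyclic alkene by an organoboron reagent: transmetalation gives an isopropenyl complex of monovalent rhodium that adds syn across C1=C2 from the exo face with carbon going to C1 (the alkene carbon remote from the bridgehead methyl), β-oxygen elimination of the C3–O bond then releases the strain, forms C2=C3 and leaves the C6 alkoxide, so C1 is set cis to O6, C7 and C8 by the bridge, and with the matched ligand any residual wrong enantiomer should react more slowly.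

**Step 6**
Reactants: 8 cyclohexenol
Product: 9 O-(C6) imidazole-1-carbothioate of 8 (configuration unchanged)
Conditions: 1,1'-thiocarbonyldiimidazole (3 equiv), DMAP (0.3 equiv), PhMe, 90 °C
Reagents that add atoms: 1,1'-thiocarbonyldiimidazole, S=C(n1ccnc1)n1ccnc1
Why: First half of the Barton–McCombie sequence: the lone, crowded C6 hydroxyl is thioacylated under neutral conditions (a xanthate made with strong base would invite acetyl migration), and thermal syn elimination cannot compete because C5 carries no hydrogen and the C1 hydrogen is trans to O6.

**Step 7**
Reactants: 9 thiocarbonyl imidazolide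
Product: 10 C6-deoxy compound: cyclohexene with isopropenyl (C1), CH2OAc (C4) and CH2OTBS (C5) all cis, C5 methyl trans to them
Conditions: Bu3SnH (5 equiv, 0.5 M), PhSeSePh (10 mol %), Et3B/air, PhMe (degassed), 25 °C
Reagents that add atoms: none
Why: Barton–McCombie deoxygenation: the stannyl radical adds to sulfur, the C6–O bond fragments to a secondary radical that takes up hydrogen, and the high stannane concentration, the very fast hydrogen donor PhSeH formed from the diselenide and the low temperature are chosen to outrun 3-exo attack of this homoallylic radical on the isopropenyl group; C1, C4 and C5 are not involved.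

**Step 8**
Reactants: 10 silyl ether
Product: 11 C8 primary alcohol (C7 acetate kept; configuration unchanged)
Conditions: HF·pyridine, pyridine, THF, 0 → 25 °C
Reagents that add atoms: none
Why: Fluoride-driven cleavage of the primary silyl ether; the pyridine-buffered reagent generates no alkoxide, so the acetate does not shift, and it is not acidic enough to protonate the two alkenes.

**Step 9**
Reactants: 11 alcohol
Product: 12 C8 aldehyde on quaternary C5 (C7 acetate kept)
Conditions: Dess–Martin periodinane, CH2Cl2, 0 → 25 °C
Reagents that add atoms: none
Why: Dess–Martin oxidation of the neopentyl primary alcohol under near-neutral conditions stops at the aldehyde, which has no α-hydrogen, so C5 cannot epimerise.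

**Step 10**
Reactants: 12 aldehyde; 13 trimethyl phosphonoacetate
Product: 14 methyl (E)-enoate C5–C8H=C9H–C10O2Me (C7 acetate kept)
Conditions: 13, NaH, THF, 0 °C; then 12, 0 → 40 °C
Reagents that add atoms: none
Why: Horner–Wadsworth–Emmons olefination adds C9 and C10; the small, reactive phosphonate anion copes with an aldehyde on a quaternary carbon, the stabilised carbanion leaves the acetate alone, and the expected E geometry is of no consequence because the double bond is reduced next.

**Step 11**
Reactants: 14 enoate
Product: 15 saturated methyl ester C5–C8H2–C9H2–C10O2Me (C7 acetate kept)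
Conditions: Cu(OAc)2·H2O (5 mol %), 1,2-bis(diphenylphosphino)benzene (5 mol %), (EtO)2MeSiH (3 equiv), t-BuOH (3 equiv), PhMe, 25 °C
Reagents that add atoms: none
Why: Copper hydride 1,4-reduction (conjugate hydrosilylation by a phosphine complex of monovalent copper): the polar hydride goes only to the electron-poor C8=C9 bond, so the isopropenyl group, C2=C3 and both esters stay, and no C8 radical arises that could attack the nearby isopropenyl group as it might in a dissolving-metal reduction.

**Step 12**
Reactants: 15 acetate ester
Product: 16 hydroxy ester (free C7H2OH; C10 methyl ester)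
Conditions: K2CO3 (0.2 equiv), MeOH, 0 → 25 °C
Reagents that add atoms: none
Why: Base-catalysed transesterification removes the acetate as methyl acetate, the exchange at the C10 methyl ester is degenerate in methanol, and doing this only after step 11 rules out oxa-Michael closure of O7 onto C8.

**Step 13**
Reactants: 16 hydroxy ester; 17 umbelliferone
Product: 18 methyl ester of the target (C7–O–C7' coumarin ether)
Conditions: PPh3, DIAD, THF, 0 → 40 °C
Reagents that add atoms: none
Why: Mitsunobu etherification: the acidic 7-hydroxyl of the coumarin displaces the oxyphosphonium derivative of the primary C7 alcohol in an SN2 step at a CH2 group, so no stereocentre is touched, and the homoallylic position of C7 excludes allylic transposition.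

**Step 14**
Reactants: 18 methyl ester
Product: 20 3-[(1R,2R,5S)-1,3-dimethyl-2-[(2-oxochromen-7-yl)oxymethyl]-5-(prop-1-en-2-yl)cyclohex-3-en-1-yl]propanoic acid (target), via lithium carboxylate 19 (not isolated)
Conditions: LiOH (3 equiv), THF/H2O, 0 → 25 °C; then 1 M HCl to pH 3
Reagents that add atoms: lithium hydroxide, [Li+].[OH-]
Why: Saponification of the unhindered methyl ester; any coumarin lactone that opens to the (Z)-2-hydroxycinnamate closes again on acidification, and neither the base nor brief dilute acid affects C1, C4, C5 or the skipped diene.

**Compound list**
1 | 2-methylfuran | Cc1ccco1 | starting material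
2 | citraconic anhydride | CC1=CC(=O)OC1=O | starting material
3 | exo-2,4-dimethyl-7-oxabicyclo[2.2.1]hept-5-ene-2,3-dicarboxylic anhydride (racemate, needed enantiomer drawn) | C[C@@]12C=C[C@@H](O1)[C@@]3(C)C(=O)OC(=O)[C@@H]23 | intermediate
4 | exo,exo diol (racemate, needed enantiomer drawn) | C[C@@]12C=C[C@@H](O1)[C@@](C)(CO)[C@H]2CO | intermediate
5 | C7 monoacetate (single enantiomer) | C[C@@]12C=C[C@@H](O1)[C@@](C)(CO)[C@H]2COC(C)=O | intermediate
6 | C7 acetate, C8 TBS ether | C[C@@]12C=C[C@@H](O1)[C@@](C)(CO[Si](C)(C)C(C)(C)C)[C@H]2COC(C)=O | intermediate
7 | isopropenylboronic acid pinacol ester | C=C(C)B1OC(C)(C)C(C)(C)O1 | starting material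
8 | ring-opened all-cis cyclohexenol | C=C(C)[C@@H]1C=C(C)[C@H](COC(C)=O)[C@](C)(CO[Si](C)(C)C(C)(C)C)[C@@H]1O | intermediate
9 | C6 imidazole-1-carbothioate | C=C(C)[C@@H]1C=C(C)[C@H](COC(C)=O)[C@](C)(CO[Si](C)(C)C(C)(C)C)[C@@H]1OC(=S)n2ccnc2 | intermediate
10 | C6-deoxy acetate silyl ether | C=C(C)[C@@H]1C=C(C)[C@H](COC(C)=O)[C@](C)(CO[Si](C)(C)C(C)(C)C)C1 | intermediate
11 | C8 alcohol | C=C(C)[C@@H]1C=C(C)[C@H](COC(C)=O)[C@](C)(CO)C1 | intermediate
12 | C8 aldehyde | C=C(C)[C@@H]1C=C(C)[C@H](COC(C)=O)[C@](C)(C=O)C1 | intermediate
13 | trimethyl phosphonoacetate | COC(=O)CP(=O)(OC)OC | starting material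
14 | (E)-enoate | C=C(C)[C@@H]1C=C(C)[C@H](COC(C)=O)[C@](C)(/C=C/C(=O)OC)C1 | intermediate
15 | saturated methyl ester, C7 acetate | C=C(C)[C@@H]1C=C(C)[C@H](COC(C)=O)[C@](C)(CCC(=O)OC)C1 | intermediate
16 | hydroxy ester | C=C(C)[C@@H]1C=C(C)[C@H](CO)[C@](C)(CCC(=O)OC)C1 | intermediate
17 | umbelliferone | O=c1ccc2ccc(O)cc2o1 | starting material
18 | methyl ester of the target | C=C(C)[C@@H]1C=C(C)[C@H](COc2ccc3ccc(=O)oc3c2)[C@](C)(CCC(=O)OC)C1 | intermediate
19 | lithium carboxylate of the target (not isolated) | C=C(C)[C@@H]1C=C(C)[C@H](COc2ccc3ccc(=O)oc3c2)[C@](C)(CCC(=O)[O-])C1.[Li+] | intermediate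
20 | CNP0301632.1 | C=C(C)[C@@H]1C=C(C)[C@H](COc2ccc3ccc(=O)oc3c2)[C@](C)(CCC(=O)O)C1 | target

Total step count: 14. Longest linear sequence: 14 steps (1/2 → 20).

**Steps most likely to fail**

Step 1. The equilibrium may lie on the side of the addends, the adduct may revert during isolation, and the sorting of orientation isomers may stay incomplete. The fallback sets out from 2 (with 1) and comes back at 4.
- Compound 2 is heated with NH4OAc in AcOH to give citraconimide F1.
- Boc2O with catalytic DMAP in MeCN converts this into N-Boc-citraconimide F2.
- This electron-poor imide is combined with 1 (CH2Cl2, 25–40 °C) to give the exo imide adduct F3. Furan adducts of this class revert far less readily than anhydride adducts, so F3 can be recrystallised free of isomers.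
- LiBH4 in THF/MeOH then cleaves both acyl–nitrogen bonds reductively, as it does with N-acyl carbamates, and gives diol 4.

Step 5. The alkenylboronate may protodeboronate faster than it transmetalates, carbometalation of the crowded alkene may be sluggish, and the aqueous base may erode the acetate. The fallback sets out from 6 and comes back at 8. It replaces the boron nucleophile with a reductive coupling of 2-bromopropene (PdCl2(PPh3)2 or NiCl2(PPh3)2 as catalyst, zinc powder, THF or MeCN, 60 °C). The alkenyl halide adds oxidatively to the zerovalent metal, the same exo syn carbometalation and β-oxygen elimination follow, and zinc closes the cycle, all without water or base. The fallback makes no compound outside the list (F0).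

Step 3. Acylation in the crowded pocket next to the bridgehead methyl may be slow, discrimination between the antipodes or between the two arms may be weak, or the sense may be reversed. The fallback sets out from 4 and comes back at 5.
- Both hydroxyls of racemic 4 are esterified with (1S)-camphanic chloride (DMAP, Et3N, CH2Cl2).
- The two diastereomers are separated by fractional crystallisation or chromatography, and the needed bis-camphanate F4 is identified by X-ray analysis with the camphanate as internal reference.
- K2CO3 in MeOH releases the enantiopure diol F5.
- The less hindered O7 is acetylated chemically (AcCl, 2,4,6-collidine, CH2Cl2, −78 °C) to give 5.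

**Further compounds**
F1 | step 1 | citraconimide (3-methyl-1H-pyrrole-2,5-dione) | CC1=CC(=O)NC1=O
F2 | step 1 | N-Boc-citraconimide | CC1=CC(=O)N(C(=O)OC(C)(C)C)C1=O
F3 | step 1 | exo N-Boc imide adduct (racemate, needed enantiomer drawn) | C[C@@]12C=C[C@@H](O1)[C@@]3(C)C(=O)N(C(=O)OC(C)(C)C)C(=O)[C@@H]23
F4 | step 3 | bis-(1S)-camphanate of the (1R,2R,3S,4S) diol | C[C@@]12C=C[C@@H](O1)[C@@](C)(COC(=O)[C@@]34CC[C@@](C)(C(=O)O3)C4(C)C)[C@H]2COC(=O)[C@@]56CC[C@@](C)(C(=O)O5)C6(C)C
F5 | step 3 | enantiopure (1R,2R,3S,4S) diol | C[C@@]12C=C[C@@H](O1)[C@@](C)(CO)[C@H]2CO
F0 | step 5 | none | none
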